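The numbers in the tables are simulated with constants of no real substance; noise was put on by code.

Plan the alpha flask around its working time rather than the 3.1 h on the clock. That is my reply to your request for a quick number, and the share it gives stands after the reckoning below.

| flask | X | J | Q | time |
|---|---|---|---|---|
| gamma | 50.0 mM | 100 mM | 1.00 mM |  |
| delta | 25.0 mM | 75.0 mM | 1.00 mM |  |
| eta | 75.0 mM | 100 mM | 1.00 mM |  |
| alpha | 100 mM | 100 mM | 1.00 mM | 3.1 h |

| gamma run: time / h | gamma run: [Z] / mM | delta run: time / h | delta run: [Z] / mM | eta run: time / h | eta run: [Z] / mM |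
|---|---|---|---|---|---|
| 0.12 | 2.11 | 0.12 | 1.86 | 0.12 | 2.32 |
| 0.28 | 4.96 | 0.28 | 4.17 | 0.28 | 5.52 |
| 0.62 | 10.71 | 0.62 | 8.24 | 0.62 | 11.46 |
| 1.4 | 22.04 | 1.4 | 14.88 | 1.4 | 24.92 |
| 3.1 | 38.67 | 3.1 | 20.55 | 3.1 | 49.26 |

(readings scatter by 0.2 mM)

- the exponent of [X] in the starting rate at the charge of the gamma run (at the point where two percent of the X have become Z) (one fixed amount of Z, the same in the runs compared)
- the exponent of [J] in the starting rate at the charge of the gamma run (at the point where two percent of the X have become Z)
- the delta run starts with 25.0 mM less of X and of J than the gamma run, and with no Z. Compared where both hold the same amount of X, once fifteen percent of what the delta run was charged with has turned into Z, is the delta run faster, slower or alike (within a tenth)?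
- Z in the alpha run at 3.1 h, as a share of the X charged
- which of these the readings show (nothing beyond the main steps / the loaded catalyst dies / the catalyst dies in pairs / the two partners rest in a complex / the catalyst wakes slowly)

- Overall: X + J -> Z, with Q as catalyst.
- Constant volume, constant temperature.
- Bound and free are read together.
- An order is taken over about fifteen percent of the charge, up and down.

I counted turnovers, meaning Z made per Q charged. Early on, at 0.28 h, the eta run has averaged 19.7 h⁻¹ and the gamma run 17.7 h⁻¹, the two readings good to about 3.62% and 4.03%. By 3.1 h the eta run has made 49.3 turnovers, fewer than the 61.1 its early pace would give. Call working hours the turnovers made by 3.1 h divided by the early turnovers per hour; for the eta run that gives: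

working hours = 49.3 / 19.7 h⁻¹ = 2.50 h

I carry those hours over to alpha. Gamma, eta and alpha share their charges of J and Q. From gamma to eta the X charge grows by a factor of 1.50 and the pace by 1.11, which reads as an order of 0.264 in X. Alpha holds 1.33 times the X of eta, so I raise eta's pace by that factor taken to this order:

alpha pace = 19.7 h⁻¹ × 1.33^0.264 = 21.3 h⁻¹

Z in alpha = 21.3 h⁻¹ × 2.50 h × 1.00 mM = 53.1 mM

Your forecast gives 54%, with a range of 49% to 59%, orders of 0.27 in X and 0.15 in J, and the delta run faster. It names this outcome: the catalyst dies in pairs, on the ground that the evidence “points to free catalyst dying, probably in pairs”. My 53.1% of the X charged stands below yours by 0.86 percentage points.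

The flask gives 54.7%, orders of 0.16 in X and 0.016 in J, the delta run faster, and this outcome: the catalyst dies in pairs.

    Q + X → QX (3060 M⁻¹ h⁻¹)
    QX + J → Jy (11660 M⁻¹ h⁻¹)
    Jy → Z + Q (21.56 h⁻¹)
    2 Q → 2 Dz (3398 M⁻¹ h⁻¹)

Alpha's 54.7 turnovers at my pace come to 2.57 h of working time. At alpha's start Jy went on to Z at 21.6 h⁻¹, more slowly than Q took up X at 306 h⁻¹ or QX took up J at 1170 h⁻¹, with Jy the resting state of Q at that moment. While Z formed, free Q between turns was also lost in pairs to Dz. The working hours of the delta run came to 1.38 h of its 3.1 h, and at 3.1 h Z stood at 82.2% of its X.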